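The butenolide ring (O, C12, C11, C7, C8) is read as one CO2 unit bridging C11 and C8. Numbering follows the germacrane skeleton (C1–C10 ring, C11 lactone α-carbon, C12 lactone carbonyl, C13 acetoxymethyl carbon). In the key step the C11 alkenyl bromide of a ten-membered cycloalkyne diol is lithiated, carboxylated with CO2 and closed onto the ring alkyne C8≡C9 by a silver salt in the same flask, forming C11–C12 and O–C8 and the E ring alkene together. The precursor comes from (R)-linalool (C1–C3, C9, C10), an Evans aldol (C4, C5) and mucobromic acid (C6, C7, C11, C13), whose dibromobutenolide acts as a cleavable template for the C7=C11 geometry.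

Key step: step 14

Remark: the C3 ketone and the C10 hydroxyl of the target could close to a transannular hemiketal; the open hydroxy ketone as drawn is taken as the target.

Step 1
Reactants: 1 (R)-linalool
Product: 2 triethyl{[(3R)-3,7-dimethylocta-1,6-dien-3-yl]oxy}silane
Conditions: TESOTf, 2,6-lutidine, CH2Cl2, 0 °C
Reagents that add atoms: triethylsilyl trifluoromethanesulfonate CC[Si](CC)(CC)OS(=O)(=O)C(F)(F)F
Why: Silyl ether formation with the silyl triflate is the standard way to cap a hindered tertiary allylic alcohol, and the C10 stereocentre carried in from linalool is not touched.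

Step 2
Reactants: 2 triethyl{[(3R)-3,7-dimethylocta-1,6-dien-3-yl]oxy}silane
Product: 3 (4R)-4-methyl-4-(triethylsilyloxy)hex-5-enal
Conditions: O3 (1 equiv, Sudan Red 7B end-point), CH2Cl2/MeOH, −78 °C; Me2S, −78 °C → rt
Reagents that add atoms: ozone [O-][O+]=O
Why: Chemoselective ozonolysis, in which the electron-rich trisubstituted alkene consumes one equivalent of ozone much faster than the vinyl group that is deactivated and shielded by the neighbouring quaternary silyloxy carbon.

Step 3
Reactants: 3 (4R)-4-methyl-4-(triethylsilyloxy)hex-5-enal; 4 (4R)-4-benzyl-3-propanoyl-1,3-oxazolidin-2-one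
Product: 5 (4R)-4-benzyl-3-[(2R,3S,6R)-3-hydroxy-2,6-dimethyl-6-(triethylsilyloxy)oct-7-enoyl]-1,3-oxazolidin-2-one
Conditions: Bu2BOTf, iPr2NEt, CH2Cl2, 0 °C; then 3, −78 → 0 °C; H2O2, pH 7 buffer, MeOH
Reagents that add atoms: none
Why: Evans syn-aldol reaction through the Z boron enolate and a chair Zimmerman–Traxler transition state, in which the (R)-benzyl auxiliary directs the aldehyde to one enolate face and so sets C4 (and the C3 carbinol, which is oxidised at the end).

Step 4
Reactants: 5 (4R)-4-benzyl-3-[(2R,3S,6R)-3-hydroxy-2,6-dimethyl-6-(triethylsilyloxy)oct-7-enoyl]-1,3-oxazolidin-2-one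
Product: 6 (4R)-4-benzyl-3-[(2R,3S,6R)-2,6-dimethyl-3,6-bis(triethylsilyloxy)oct-7-enoyl]-1,3-oxazolidin-2-one
Conditions: TESOTf, 2,6-lutidine, CH2Cl2, −78 → 0 °C
Reagents that add atoms: triethylsilyl trifluoromethanesulfonate CC[Si](CC)(CC)OS(=O)(=O)C(F)(F)F
Why: Silyl ether formation on the secondary aldol hydroxyl blocks retro-aldol cleavage and keeps C3 masked until the final oxidation.

Step 5
Reactants: 6 (4R)-4-benzyl-3-[(2R,3S,6R)-2,6-dimethyl-3,6-bis(triethylsilyloxy)oct-7-enoyl]-1,3-oxazolidin-2-one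
Product: 7 (2S,3S,6R)-2,6-dimethyl-3,6-bis(triethylsilyloxy)oct-7-en-1-ol
Conditions: LiBH4, H2O (1 equiv), Et2O, 0 °C
Reagents that add atoms: none
Why: Reductive cleavage of the N-acyl oxazolidinone with LiBH4 should give the primary C5 alcohol without epimerising C4 and releases the auxiliary.

Step 6
Reactants: 7 (2S,3S,6R)-2,6-dimethyl-3,6-bis(triethylsilyloxy)oct-7-en-1-ol
Product: 8 (2R,5S,6S)-7-hydroxy-2,6-dimethyl-2,5-bis(triethylsilyloxy)heptanal
Conditions: O3, CH2Cl2, −78 °C; PPh3, −78 °C → rt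
Reagents that add atoms: ozone [O-][O+]=O
Why: Ozonolysis of the remaining vinyl group with reductive work-up should give the non-enolisable α-silyloxy aldehyde at C9.

Step 7
Reactants: 8 (2R,5S,6S)-7-hydroxy-2,6-dimethyl-2,5-bis(triethylsilyloxy)heptanal
Product: 9 (2S,3S,6R)-2,6-dimethyl-3,6-bis(triethylsilyloxy)oct-7-yn-1-ol
Conditions: dimethyl (1-diazo-2-oxopropyl)phosphonate, K2CO3, MeOH, 0 °C → rt
Reagents that add atoms: dimethyl (1-diazo-2-oxopropyl)phosphonate CC(=O)C(=[N+]=[N-])P(=O)(OC)OC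
Why: Ohira–Bestmann (Seyferth–Gilbert) homologation converts the aldehyde into the terminal alkyne (new carbon C8) under mild carbonate conditions, and the quaternary α-carbon cannot epimerise.

Step 8
Reactants: 9 (2S,3S,6R)-2,6-dimethyl-3,6-bis(triethylsilyloxy)oct-7-yn-1-ol
Product: 11 (2S,3S,6R)-2,6-dimethyl-3,6-bis(triethylsilyloxy)-8-(trimethylsilyl)oct-7-yn-1-ol, via bis-silyl ether 10 (not isolated)
Conditions: n-BuLi (2.2 equiv), THF, −78 °C; Me3SiCl (2.5 equiv), −78 → 0 °C; then citric acid, MeOH, rt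
Reagents that add atoms: chlorotrimethylsilane C[Si](C)(C)Cl
Why: Acetylide silylation after double deprotonation gives the C,O-bis-silyl compound, whose labile primary O–SiMe3 bond alone is cleaved by mild acidic methanolysis.

Step 9
Reactants: 11 (2S,3S,6R)-2,6-dimethyl-3,6-bis(triethylsilyloxy)-8-(trimethylsilyl)oct-7-yn-1-ol
Product: 12 [(3R,6S,7R)-8-iodo-3,7-dimethyl-3,6-bis(triethylsilyloxy)oct-1-yn-1-yl]trimethylsilane
Conditions: I2, PPh3, imidazole, CH2Cl2, 0 °C → rt
Reagents that add atoms: iodine II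
Why: Appel-type iodination turns the primary alcohol into the iodide by SN2 displacement and should leave the silyl ethers and the silylalkyne intact.

Step 10
Reactants: 13 mucobromic acid
Product: 14 methyl (2Z)-2,3-dibromo-4-oxobut-2-enoate
Conditions: MeI, NaHCO3, DMF, rt
Reagents that add atoms: iodomethane CI
Why: In bicarbonate the lactol opens to the (Z)-aldehyde carboxylate, which is O-methylated to the open-chain ester in the same way as 2-formylbenzoic acid (carboxylate alkylation).

Step 11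
Reactants: 12 [(3R,6S,7R)-8-iodo-3,7-dimethyl-3,6-bis(triethylsilyloxy)oct-1-yn-1-yl]trimethylsilane; 14 methyl (2Z)-2,3-dibromo-4-oxobut-2-enoate
Product: 16 (5R)-3,4-dibromo-5-[(2S,3S,6R)-2,6-dimethyl-3,6-bis(triethylsilyloxy)-8-(trimethylsilyl)oct-7-yn-1-yl]furan-2(5H)-one, via mixed diorganozinc 15 (not isolated)
Conditions: Et2Zn (neat, 5 equiv), CuI (0.3 mol %), 55 °C, then volatiles removed; (Me3SiCH2)2Zn, toluene, rt; then 14, Ti(OiPr)4 (2 equiv), (1S,2S)-1,2-bis(trifluoromethanesulfonamido)cyclohexane (8 mol %), toluene, −20 °C; aq. NH4Cl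
Reagents that add atoms: none
Why: Iodine–zinc exchange gives a salt-free mixed diorganozinc whose alkyl group adds to the aldehyde under Ti(OiPr)4/bis-sulfonamide catalysis (Knochel-type enantioselective alkylzinc addition), the (1S,2S)-ligand being predicted from the known facial preference of this catalyst to give the 6R alkoxide, which lactonises onto the cis ester.

Step 12
Reactants: 16 (5R)-3,4-dibromo-5-[(2S,3S,6R)-2,6-dimethyl-3,6-bis(triethylsilyloxy)-8-(trimethylsilyl)oct-7-yn-1-yl]furan-2(5H)-one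
Product: 17 (3S,4S,6R,10R)-11-bromo-3,10-bis(triethylsilyloxy)-12-norgermacr-7(11)-en-8-yn-13,6-olide
Conditions: Pd(PPh3)4 (10 mol %), CuCl (20 mol %), DMF (0.002 M, slow addition), 80 °C, argon
Reagents that add atoms: none
Why: Sila-Sonogashira coupling, in which CuCl moves the alkynyl group from silicon to copper without base and the acetylide couples with the more electrophilic β-bromide (C7–Br) of the dibromobutenolide, high dilution favouring closure to the ten-membered cycloalkyne.

Step 13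
Reactants: 17 (3S,4S,6R,10R)-11-bromo-3,10-bis(triethylsilyloxy)-12-norgermacr-7(11)-en-8-yn-13,6-olide
Product: 18 (3S,4S,6R,10R,7(11)E)-11-bromo-3,10-bis(triethylsilyloxy)-12-norgermacr-7(11)-en-8-yne-6,13-diol
Conditions: iBu2AlH (4 equiv), CH2Cl2, −78 → 0 °C; Rochelle salt work-up
Reagents that add atoms: none
Why: Exhaustive hydride reduction of the butenolide (lactone to lactol to diol) opens the template to the cis-2-ene-1,4-diol, so the ring-derived geometry leaves the bromine on C11 cis to the alkyne on C7.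

Step 14
Reactants: 18 (3S,4S,6R,10R,7(11)E)-11-bromo-3,10-bis(triethylsilyloxy)-12-norgermacr-7(11)-en-8-yne-6,13-diol
Product: 21 (3S,4S,6R,10R,8Z)-6,13-dihydroxy-3,10-bis(triethylsilyloxy)germacra-7(11),8-dien-12,8-olide, via alkenyllithium 19 (not isolated), via enynoic acid 20 (not isolated)
Conditions: t-BuLi (4.3 equiv), THF, −78 °C; CO2 (gas), −78 → −20 °C; then AcOH, MeOH, AgNO3 (1.3 equiv), 0 °C → rt, dark
Reagents that add atoms: carbon dioxide O=C=O
Why: After deprotonation of both hydroxyls, bromine–lithium exchange gives the configurationally stable C11 alkenyllithium 19, which adds to CO2 with retention and forms the C11–C12 bond; the resulting enynoate 20 carries its carboxylate cis to the ring alkyne, and silver activation of C8≡C9 then induces anti attack of the carboxylate oxygen on C8 followed by protodemetalation, forming the O–C8 bond. The closest known reactions are the carboxylation of alkenyllithiums and the AgNO3-catalysed cycloisomerisation of (Z)-2-en-4-ynoic acids to (Z)-γ-ylidene butenolides. The butenolide ring closes in the 5-exo-dig mode. No stereocentre is formed; the anti addition across the cycloalkyne fixes the Z ylidene (lactone oxygen cis to C10) and therefore the E ring alkene C8=C9. The step needs 5-exo instead of 6-endo closure, secured by the silver catalyst and by the quaternary C10 that shields C9, and it needs the carboxylate rather than a hydroxyl to reach the alkyne, secured by the template-derived alkene geometry that places only C12 cis to C8. Exchange must outrun addition of t-BuLi to the enyne, which the fully substituted C11 and C10 and the temperature of −78 °C should ensure, and release of cycloalkyne strain adds driving force.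

Step 15
Reactants: 21 (3S,4S,6R,10R,8Z)-6,13-dihydroxy-3,10-bis(triethylsilyloxy)germacra-7(11),8-dien-12,8-olide
Product: 22 (3S,4S,6R,10R,8Z)-13-acetoxy-6-hydroxy-3,10-bis(triethylsilyloxy)germacra-7(11),8-dien-12,8-olide
Conditions: AcCl (1.1 equiv), 2,4,6-collidine, CH2Cl2, −78 °C
Reagents that add atoms: acetyl chloride CC(=O)Cl
Why: Selective acetylation of the primary allylic alcohol in the presence of the hindered secondary one with AcCl/collidine at low temperature.

Step 16
Reactants: 22 (3S,4S,6R,10R,8Z)-13-acetoxy-6-hydroxy-3,10-bis(triethylsilyloxy)germacra-7(11),8-dien-12,8-olide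
Product: 23 (3S,4S,6R,10R,8Z)-13-acetoxy-6-(3-methylbut-2-enoyloxy)-3,10-bis(triethylsilyloxy)germacra-7(11),8-dien-12,8-olide
Conditions: 3-methylbut-2-enoyl chloride, pyridine, DMAP (cat.), CH2Cl2, 0 °C → rt
Reagents that add atoms: 3-methylbut-2-enoyl chloride CC(C)=CC(=O)Cl
Why: Pyridine/DMAP-mediated acylation of the remaining secondary alcohol with the acid chloride, the weak base limiting deconjugation of the senecioyl group.

Step 17
Reactants: 23 (3S,4S,6R,10R,8Z)-13-acetoxy-6-(3-methylbut-2-enoyloxy)-3,10-bis(triethylsilyloxy)germacra-7(11),8-dien-12,8-olide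
Product: 24 (3S,4S,6R,10R,8Z)-13-acetoxy-3,10-dihydroxy-6-(3-methylbut-2-enoyloxy)germacra-7(11),8-dien-12,8-olide
Conditions: HF·pyridine, pyridine, THF, 0 °C → rt
Reagents that add atoms: none
Why: Fluoride cleavage of both triethylsilyl ethers with buffered HF·pyridine, conditions that the enol lactone and the two esters should tolerate.

Step 18
Reactants: 24 (3S,4S,6R,10R,8Z)-13-acetoxy-3,10-dihydroxy-6-(3-methylbut-2-enoyloxy)germacra-7(11),8-dien-12,8-olide
Product: 25 (4S,6R,10R,8Z)-13-acetoxy-10-hydroxy-6-(3-methylbut-2-enoyloxy)-3-oxogermacra-7(11),8-dien-12,8-olide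
Conditions: Dess–Martin periodinane, pyridine, CH2Cl2, 0 °C → rt
Reagents that add atoms: none
Why: Dess–Martin oxidation converts the secondary C3 alcohol into the ketone under buffered non-basic conditions that neither touch the tertiary alcohol nor epimerise C4.

Compound list
1 | (R)-linalool, (3R)-3,7-dimethylocta-1,6-dien-3-ol | C=C[C@](C)(O)CCC=C(C)C | starting material
2 | triethyl{[(3R)-3,7-dimethylocta-1,6-dien-3-yl]oxy}silane | C=C[C@](C)(O[Si](CC)(CC)CC)CCC=C(C)C | intermediate
3 | (4R)-4-methyl-4-(triethylsilyloxy)hex-5-enal | C=C[C@](C)(O[Si](CC)(CC)CC)CCC=O | intermediate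
4 | (4R)-4-benzyl-3-propanoyl-1,3-oxazolidin-2-one | CCC(=O)N1[C@H](Cc2ccccc2)COC1=O | starting material
5 | (4R)-4-benzyl-3-[(2R,3S,6R)-3-hydroxy-2,6-dimethyl-6-(triethylsilyloxy)oct-7-enoyl]-1,3-oxazolidin-2-one | C=C[C@](C)(O[Si](CC)(CC)CC)CC[C@H](O)[C@@H](C)C(=O)N1[C@H](Cc2ccccc2)COC1=O | intermediate
6 | (4R)-4-benzyl-3-[(2R,3S,6R)-2,6-dimethyl-3,6-bis(triethylsilyloxy)oct-7-enoyl]-1,3-oxazolidin-2-one | C=C[C@](C)(O[Si](CC)(CC)CC)CC[C@H](O[Si](CC)(CC)CC)[C@@H](C)C(=O)N1[C@H](Cc2ccccc2)COC1=O | intermediate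
7 | (2S,3S,6R)-2,6-dimethyl-3,6-bis(triethylsilyloxy)oct-7-en-1-ol | C=C[C@](C)(O[Si](CC)(CC)CC)CC[C@H](O[Si](CC)(CC)CC)[C@@H](C)CO | intermediate
8 | (2R,5S,6S)-7-hydroxy-2,6-dimethyl-2,5-bis(triethylsilyloxy)heptanal | O=C[C@](C)(O[Si](CC)(CC)CC)CC[C@H](O[Si](CC)(CC)CC)[C@@H](C)CO | intermediate
9 | (2S,3S,6R)-2,6-dimethyl-3,6-bis(triethylsilyloxy)oct-7-yn-1-ol | C#C[C@](C)(O[Si](CC)(CC)CC)CC[C@H](O[Si](CC)(CC)CC)[C@@H](C)CO | intermediate
10 | trimethyl{[(2S,3S,6R)-2,6-dimethyl-3,6-bis(triethylsilyloxy)-8-(trimethylsilyl)oct-7-yn-1-yl]oxy}silane | C[Si](C)(C)C#C[C@](C)(O[Si](CC)(CC)CC)CC[C@H](O[Si](CC)(CC)CC)[C@@H](C)CO[Si](C)(C)C | intermediate (not isolated)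
11 | (2S,3S,6R)-2,6-dimethyl-3,6-bis(triethylsilyloxy)-8-(trimethylsilyl)oct-7-yn-1-ol | C[Si](C)(C)C#C[C@](C)(O[Si](CC)(CC)CC)CC[C@H](O[Si](CC)(CC)CC)[C@@H](C)CO | intermediate
12 | [(3R,6S,7R)-8-iodo-3,7-dimethyl-3,6-bis(triethylsilyloxy)oct-1-yn-1-yl]trimethylsilane | C[Si](C)(C)C#C[C@](C)(O[Si](CC)(CC)CC)CC[C@H](O[Si](CC)(CC)CC)[C@@H](C)CI | intermediate
13 | mucobromic acid, 3,4-dibromo-5-hydroxyfuran-2(5H)-one (racemic lactol) | OC1OC(=O)C(Br)=C1Br | starting material
14 | methyl (2Z)-2,3-dibromo-4-oxobut-2-enoate | COC(=O)/C(Br)=C(Br)\C=O | intermediate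
15 | [(2R,3S,6R)-2,6-dimethyl-3,6-bis(triethylsilyloxy)-8-(trimethylsilyl)oct-7-yn-1-yl](trimethylsilylmethyl)zinc | C[Si](C)(C)C#C[C@](C)(O[Si](CC)(CC)CC)CC[C@H](O[Si](CC)(CC)CC)[C@@H](C)C[Zn]C[Si](C)(C)C | intermediate (not isolated)
16 | (5R)-3,4-dibromo-5-[(2S,3S,6R)-2,6-dimethyl-3,6-bis(triethylsilyloxy)-8-(trimethylsilyl)oct-7-yn-1-yl]furan-2(5H)-one | C[Si](C)(C)C#C[C@](C)(O[Si](CC)(CC)CC)CC[C@H](O[Si](CC)(CC)CC)[C@@H](C)C[C@H]1OC(=O)C(Br)=C1Br | intermediate
17 | (3S,4S,6R,10R)-11-bromo-3,10-bis(triethylsilyloxy)-12-norgermacr-7(11)-en-8-yn-13,6-olide (bromobutenolide fused at C6/C7 to the ten-membered cycloalkyne) | C1#C[C@](C)(O[Si](CC)(CC)CC)CC[C@H](O[Si](CC)(CC)CC)[C@@H](C)C[C@H]2OC(=O)C(Br)=C12 | intermediate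
18 | (3S,4S,6R,10R,7(11)E)-11-bromo-3,10-bis(triethylsilyloxy)-12-norgermacr-7(11)-en-8-yne-6,13-diol (Br cis to the ring alkyne) | OC/C(Br)=C1/C#C[C@](C)(O[Si](CC)(CC)CC)CC[C@H](O[Si](CC)(CC)CC)[C@@H](C)C[C@H]1O | intermediate
19 | C11-lithio derivative of the dilithium 6,13-dialkoxide of 18 | [Li]OC/C([Li])=C1/C#C[C@](C)(O[Si](CC)(CC)CC)CC[C@H](O[Si](CC)(CC)CC)[C@@H](C)C[C@H]1O[Li] | intermediate (not isolated)
20 | (3S,4S,6R,10R,7(11)E)-6,13-dihydroxy-3,10-bis(triethylsilyloxy)germacr-7(11)-en-8-yn-12-oic acid (carboxyl cis to the ring alkyne; formed as its lithium salt) | OC/C(C(=O)O)=C1/C#C[C@](C)(O[Si](CC)(CC)CC)CC[C@H](O[Si](CC)(CC)CC)[C@@H](C)C[C@H]1O | intermediate (not isolated)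
21 | (3S,4S,6R,10R,8Z)-6,13-dihydroxy-3,10-bis(triethylsilyloxy)germacra-7(11),8-dien-12,8-olide | OCC1=C2/C(=C/[C@](C)(O[Si](CC)(CC)CC)CC[C@H](O[Si](CC)(CC)CC)[C@@H](C)C[C@H]2O)OC1=O | intermediate
22 | (3S,4S,6R,10R,8Z)-13-acetoxy-6-hydroxy-3,10-bis(triethylsilyloxy)germacra-7(11),8-dien-12,8-olide | CC(=O)OCC1=C2/C(=C/[C@](C)(O[Si](CC)(CC)CC)CC[C@H](O[Si](CC)(CC)CC)[C@@H](C)C[C@H]2O)OC1=O | intermediate
23 | (3S,4S,6R,10R,8Z)-13-acetoxy-6-(3-methylbut-2-enoyloxy)-3,10-bis(triethylsilyloxy)germacra-7(11),8-dien-12,8-olide | CC(=O)OCC1=C2/C(=C/[C@](C)(O[Si](CC)(CC)CC)CC[C@H](O[Si](CC)(CC)CC)[C@@H](C)C[C@H]2OC(=O)C=C(C)C)OC1=O | intermediate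
24 | (3S,4S,6R,10R,8Z)-13-acetoxy-3,10-dihydroxy-6-(3-methylbut-2-enoyloxy)germacra-7(11),8-dien-12,8-olide | CC(=O)OCC1=C2/C(=C/[C@](C)(O)CC[C@H](O)[C@@H](C)C[C@H]2OC(=O)C=C(C)C)OC1=O | intermediate
25 | (4S,6R,10R,8Z)-13-acetoxy-10-hydroxy-6-(3-methylbut-2-enoyloxy)-3-oxogermacra-7(11),8-dien-12,8-olide | CC(=O)OCC1=C2/C(=C/[C@](C)(O)CCC(=O)[C@@H](C)C[C@H]2OC(=O)C=C(C)C)OC1=O | target

Total step count: 18. Longest linear sequence: 17 (steps 1–9 and 11–18; step 10 is a one-step side branch).

Steps most likely to fail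

1. Step 12 (macrocyclisation). Intermolecular coupling may outrun ring closure, the silicon-to-copper transfer may be slow with a bromide electrophile, the strained ten-membered enyne may form reluctantly, and prolonged heating may erode the C6 configuration. Fallback: setting out from 16, the silylalkyne is protodesilylated with catalytic AgNO3 in aqueous acetone to the terminal alkyne F1, which is stannylated with Bu3SnOMe to the alkynylstannane F2. F2 is then closed by a base-free intramolecular Stille coupling (Pd2(dba)3, AsPh3, high dilution), which returns to the route at 17. This replaces the in situ copper acetylide by a pre-formed, isolated tin nucleophile.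

2. Step 14 (key step). The exchange may be incomplete, the alkenyllithium may be protonated before carboxylation, t-BuLi may add to the enyne, or the cyclisation may go 6-endo or be intercepted by a neighbouring hydroxyl. Fallback: setting out from 18, the alkenyl bromide is methoxycarbonylated (CO, MeOH, Pd(OAc)2, dppf, Et3N) to the methyl ester F3. F3 is saponified with LiOH to the acid 20, now isolated, and 20 is cyclised with catalytic AgNO3, which returns to the route at 21. The two bonds are then made in separate operations.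

3. Step 11 (enantioselective alkylzinc addition). Facial selectivity may be poor with this unusually electron-poor, ester-bearing aldehyde, the uncatalysed background addition may compete, and alkoxide may substitute a vinylic bromide. Fallback: setting out from 12 and 14, the same zinc reagent is added with Ti(OiPr)4 alone (no chiral ligand), which should give 16 together with its C6 epimer F4. The two diastereomers are separated by chromatography, and F4 is equilibrated at C6 with catalytic DBU (through the 2-hydroxyfuran tautomer) and recycled, returning to the route at 16. Catalyst control is thus replaced by separation and epimerisation.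

Further compounds
F1 | step 12 | (5R)-3,4-dibromo-5-[(2S,3S,6R)-2,6-dimethyl-3,6-bis(triethylsilyloxy)oct-7-yn-1-yl]furan-2(5H)-one | C#C[C@](C)(O[Si](CC)(CC)CC)CC[C@H](O[Si](CC)(CC)CC)[C@@H](C)C[C@H]1OC(=O)C(Br)=C1Br
F2 | step 12 | (5R)-3,4-dibromo-5-[(2S,3S,6R)-2,6-dimethyl-3,6-bis(triethylsilyloxy)-8-(tributylstannyl)oct-7-yn-1-yl]furan-2(5H)-one | CCCC[Sn](CCCC)(CCCC)C#C[C@](C)(O[Si](CC)(CC)CC)CC[C@H](O[Si](CC)(CC)CC)[C@@H](C)C[C@H]1OC(=O)C(Br)=C1Br
F3 | step 14 | methyl (3S,4S,6R,10R,7(11)E)-6,13-dihydroxy-3,10-bis(triethylsilyloxy)germacr-7(11)-en-8-yn-12-oate | OC/C(C(=O)OC)=C1/C#C[C@](C)(O[Si](CC)(CC)CC)CC[C@H](O[Si](CC)(CC)CC)[C@@H](C)C[C@H]1O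
F4 | step 11 | (5S)-3,4-dibromo-5-[(2S,3S,6R)-2,6-dimethyl-3,6-bis(triethylsilyloxy)-8-(trimethylsilyl)oct-7-yn-1-yl]furan-2(5H)-one | C[Si](C)(C)C#C[C@](C)(O[Si](CC)(CC)CC)CC[C@H](O[Si](CC)(CC)CC)[C@@H](C)C[C@@H]1OC(=O)C(Br)=C1Br
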